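The numbers in the tables stem from a simulated flask from invented constants; the scatter is artificial.

Divide the equivalents of nucleophile by the fraction of electrophile gone in the quick first stretch: ochre gives 1.87 and green, at its lowest reading, 1.98, so you take two nucleophile per electrophile.

| setting | ochre | green | eta | alpha |
|---|---|---|---|---|
| electrophile | 20 mM | 20 mM | 20 mM | 20 mM |
| nucleophile | 0.88 equiv | 1.8 equiv | 1.10 equiv | 2.10 equiv |
| remark | run made earlier | run made earlier |  |  |
| time |  |  | 6.0 min | 6.0 min |

| run | time / min | electrophile / % | target / % |
|---|---|---|---|
| ochre | 0.500 | 53 | 42 |
| ochre | 0.667 | 57 | 40 |
| ochre | 1.00 | 52 | 37 |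
| ochre | 1.50 | 56 | 36 |
| ochre | 2.50 | 46 | 36 |
| ochre | 4.00 | 45 | 33 |
| ochre | 6.00 | 42 | 27 |
| green | 0.333 | 26 | 73 |
| green | 1.00 | 17 | 77 |
| green | 1.50 | 13 | 79 |
| green | 2.50 | 10 | 79 |
| green | 4.00 | 9 | 77 |
| green | 5.00 | 12 | 73 |
| green | 6.00 | 12 | 68 |

(each reading ± 2 percentage points)

- part of the electrophile that has reacted at the end, eta
- part of the electrophile that has reacted at the end, alpha
- what raising the equivalents of nucleophile from its lowest to its highest value here does to the part of the electrophile that has reacted (changes below 5 percentage points count as none) (it rises / it falls / no change)



In eta the nucleophile is the limiting reagent, and the burst should stop at 55.0% reacted. After that, ochre loses target slowly. Take the drift constant, the target fraction lost per minute divided by the product of the electrophile and target fractions 0.166 min⁻¹, with each curve replaced by the mean of its ends, at this charge of electrophile. Each unit of drift takes one electrophile and one target. For eta, try ochre's drop of 15 percentage points: the means then give 18 points, and a second pass gives 17 points, so the means cost about a point. Your reckoning is 71.6% reacted. Alpha's ratio gives 105%, above the charge, so you expect more than the 91.0% read at green's lowest reading.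

The forecast, reasoning that “roughly two nucleophile are spent per electrophile”, says 66% for eta, below your figure, 97% for alpha, and it rises.

The flasks give 69.8% for eta and 95.8% for alpha, and it rises by 26 points.

    electrophile + nucleophile ⇌ acid set free + target (K = 0.480, k = 5.00 M⁻¹ s⁻¹)
    electrophile + target → side product (k = 0.140 M⁻¹ s⁻¹)
    nucleophile + acid set free ⇌ protonated nucleophile, settled at all times (K = 19000 M⁻¹)

In eta the forward half-life of electrophile in the first step, 0.11 min as charged, is far shorter than the 4.1 min of target in the step to side product, and that one is shorter than the 6.0 min of the run. Eta's 33.2% of side product counts two electrophiles per molecule, so 16.6% of target went that way, against your drop of 17 points. Moved alone by equal factors, the settings tried shift eta's answer in the order nucleophile (12 points), then electrophile (3.2 points), then time (3 points), and that answer has moved 5 points at 0.986 equiv and at 1.23 equiv of nucleophile, so the equivalents are where a run could show the forecast for eta wrong.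

In a second flask, eta's recipe at 5.0 mM of electrophile, the drift constant taken in proportion to that charge is 0.0416 min⁻¹, and two passes give a drop of 5.4 points, so your reckoning there is 60.4% reacted. The flask gives 57.5% reacted, with 46.6% of target and 10.9% of side product, which is 5.45% of target spent.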